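**Plan**

- Numbering: phthalide C1 (lactone C=O), O2, C3, C3a, C4–C7, C7a; side chain C1'–C14' on C3. The benzene ring (C3a, C4, C5, C6, C7, C7a) has oxygen on C5 and C7, the carboxyl carbon C1 on C7a and the carbinol C3 on C3a. This is the alternating pattern of a folded tetraketide, so the ring can be made from an open poly-β-carbonyl chain by aldol condensation across C7a–C3a.
- Cuts, in retrosynthetic order: C13' ketone back to a terminal alkene; acetate and both O-methyl groups; lactone bond C1–O2 (back to an acetonide-masked salicylate with a C3 silyl ether); ring bond C7a–C3a (back to a 6-(2,4-dioxoalkyl)dioxinone); C4–C3a (Claisen); C1'–C2' (Grignard reagent plus glycidate); C11'–C12' (allyl plus epoxide).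
- Forward order: the chain is built from C14' to C3a (steps 1–7) and joined to the dioxinone unit (step 9). The benzene ring is closed (step 10), then the lactone ring (step 11), followed by O-methylation, acetylation and Wacker oxidation.
- Stereochemistry: C10' (R) comes from hydrolytic kinetic resolution of a terminal epoxide and C3 (S) from methyl (S)-glycidate. Neither C–O bond is broken afterwards, and the key step creates no stereocentre.

Key step: step 10

Remarks: TBS = tert-butyldimethylsilyl, TBSO = its ether. salen = dianion of N,N'-bis(3,5-di-tert-butylsalicylidene)-(1R,2R)-cyclohexane-1,2-diamine. Organometallic steps are taken to be quenched with water.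

**Route**

Step 1
Reactants: 1 10-bromodec-1-ene
Product: 2 rac-2-(8-bromooctyl)oxirane
Conditions: mCPBA, CH2Cl2, 0 °C to rt
Reagents that add atoms: mCPBA (3-chloroperoxybenzoic acid), OOC(=O)c1cccc(Cl)c1
Why: Prilezhaev epoxidation of an unhindered terminal alkene, to which the primary bromide is inert.

Step 2
Reactants: 2 rac-2-(8-bromooctyl)oxirane
Product: 3 (R)-2-(8-bromooctyl)oxirane
Conditions: (R,R)-(salen)Co(OAc) (trivalent cobalt, 0.5 mol%), H2O (0.55 equiv), THF, 0 °C to rt
Reagents that add atoms: none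
Why: Jacobsen hydrolytic kinetic resolution, in which the (R,R)-catalyst should hydrate the (S)-epoxide to the diol and leave the (R)-epoxide, so that the future C10' is fixed here (at most half of 2 can be carried on).

Step 3
Reactants: 3 (R)-2-(8-bromooctyl)oxirane; 4 allylmagnesium bromide
Product: 5 (5R)-13-bromotridec-1-en-5-ol
Conditions: CuI (10 mol%), THF, –40 °C
Reagents that add atoms: none
Why: Copper-catalysed Grignard opening of a terminal epoxide at its CH2 carbon (SN2), which leaves the C–O bond of the stereocentre untouched, while the primary bromide should not couple at this temperature.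

Step 4
Reactants: 5 (5R)-13-bromotridec-1-en-5-ol
Product: 6 (5R)-13-bromo-5-(TBSO)tridec-1-ene
Conditions: TBSOTf, 2,6-lutidine, CH2Cl2, –78 to 0 °C
Reagents that add atoms: TBSOTf (tert-butyldimethylsilyl trifluoromethanesulfonate), CC(C)(C)[Si](C)(C)OS(=O)(=O)C(F)(F)F
Why: Silyl ether formation on a secondary alcohol with a non-nucleophilic base, which cannot displace the bromide.

Step 5
Reactants: 6 (5R)-13-bromo-5-(TBSO)tridec-1-ene; 7 methyl (S)-glycidate
Product: 9 methyl (2S,12R)-12-(TBSO)-2-hydroxyhexadec-15-enoate, via Grignard reagent 8 (not isolated)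
Conditions: Mg, THF, rt; then added to 7, CuI (10 mol%), THF, –78 to –40 °C
Reagents that add atoms: none
Why: Grignard formation followed by copper-catalysed opening of the glycidic ester at C3 (SN2 at the CH2), which should outpace ester addition at low temperature and transfers the (S) centre of the glycidate unchanged to the future C3.

Step 6
Reactants: 9 methyl (2S,12R)-12-(TBSO)-2-hydroxyhexadec-15-enoate
Product: 10 methyl (2S,12R)-2,12-bis(TBSO)hexadec-15-enoate
Conditions: TBSOTf, 2,6-lutidine, CH2Cl2, –78 to 0 °C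
Reagents that add atoms: TBSOTf (tert-butyldimethylsilyl trifluoromethanesulfonate), CC(C)(C)[Si](C)(C)OS(=O)(=O)C(F)(F)F
Why: Silyl ether formation, which masks the C3 oxygen so that it cannot add to a carbonyl in the polycarbonyl stage and can be removed together with the C10' ether.

Step 7
Reactants: 10 methyl (2S,12R)-2,12-bis(TBSO)hexadec-15-enoate
Product: 11 (2S,12R)-2,12-bis(TBSO)-N-methoxy-N-methylhexadec-15-enamide
Conditions: MeNHOMe·HCl, iPrMgCl, THF, –20 to 0 °C
Reagents that add atoms: N,O-dimethylhydroxylamine hydrochloride, CNOC.Cl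
Why: Weinreb amide formation by aminolysis of the methyl ester with the chloromagnesium amide, conditions under which α-silyloxy esters are not expected to enolise.

Step 8
Reactants: 12 2,2,6-trimethyl-4H-1,3-dioxin-4-one
Product: 14 2,2-dimethyl-6-(2-oxopropyl)-4H-1,3-dioxin-4-one, via lithium dienolate 13 (not isolated)
Conditions: LiN(SiMe3)2 (2 equiv per AcCl), THF, –78 °C; AcCl, –78 to –20 °C
Reagents that add atoms: acetyl chloride, CC(=O)Cl
Why: Vinylogous Claisen C-acylation of the dioxinone dienolate at its γ-carbon, with the second equivalent of base absorbing the more acidic product.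

Step 9
Reactants: 14 2,2-dimethyl-6-(2-oxopropyl)-4H-1,3-dioxin-4-one; 11 (2S,12R)-2,12-bis(TBSO)-N-methoxy-N-methylhexadec-15-enamide
Product: 16 6-[(5S,15R)-5,15-bis(TBSO)-2,4-dioxononadec-18-enyl]-2,2-dimethyl-4H-1,3-dioxin-4-one, via dilithio dianion 15 (not isolated)
Conditions: LiN(iPr)2 (2 equiv per 14; 14 in excess over 11), THF, –78 °C; then 11, –78 to –40 °C
Reagents that add atoms: none
Why: Claisen-type acylation of the keto-dioxinone dianion at its terminal, more nucleophilic carbon by the Weinreb amide, whose chelated tetrahedral adduct should prevent over-addition and keep the C3 hydrogen non-acidic until the quench.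

Step 10
Reactants: 16 6-[(5S,15R)-5,15-bis(TBSO)-2,4-dioxononadec-18-enyl]-2,2-dimethyl-4H-1,3-dioxin-4-one
Product: 18 5-[(1S,11R)-1,11-bis(TBSO)pentadec-14-enyl]-7-hydroxy-2,2-dimethyl-4H-1,3-benzodioxin-4-one, via aldol adduct 17 (not isolated)
Conditions: Et3N, CH2Cl2, rt
Reagents that add atoms: none
Why: Et3N reversibly deprotonates the CH2 between the dioxinone and the first ketone, and the dienolate attacks through the dioxinone α-carbon (future C7a) onto the distal α-silyloxy ketone (future C3a) to give aldol adduct 17, which loses water by E1cB elimination and enolises its remaining ring ketone to the C5 phenol. The closest known reaction type is the amine-mediated aldol aromatisation of 6-(2,4-dioxoalkyl)-1,3-dioxin-4-ones to acetonide-masked resorcylates, the laboratory counterpart of polyketide cyclisation. The benzene ring closes by a 6-(enolexo)-exo-trig aldol addition (the dioxinone enol C=C lies outside the new ring and the ketone oxygen is exocyclic), made irreversible by dehydration and aromatisation. No stereocentre is formed, and C3 should keep its (S) configuration because its hydrogen is flanked by only one carbonyl and is far less acidic than the two doubly activated CH2 groups that the weak base addresses. The step needs C-cyclisation at C7a–C3a in preference to O-cyclisation or other aldol modes: only this bond gives a six-membered carbocycle (the nearer ketone would give a four-membered ring), the C3 silyl ether keeps that oxygen from adding to a carbonyl, and the dioxinone masks C1 and the C7 oxygen so that neither lactonisation nor decarboxylation can intervene before the arene exists.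

Step 11
Reactants: 18 5-[(1S,11R)-1,11-bis(TBSO)pentadec-14-enyl]-7-hydroxy-2,2-dimethyl-4H-1,3-benzodioxin-4-one
Product: 20 (3S)-5,7-dihydroxy-3-[(10R)-10-hydroxytetradec-13-enyl]isobenzofuran-1(3H)-one, via desilylated triol 19 (not isolated)
Conditions: Bu4NF (4 equiv), THF, 0 °C to rt
Reagents that add atoms: none
Why: Fluoride desilylation followed by lactonisation, in which the C3 alkoxide attacks the benzodioxinone carbonyl (5-exo-trig acyl transfer) and the hemiketal leaving group collapses to acetone and the C7 phenoxide, with the C3–O bond and hence the (S) configuration untouched.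

Step 12
Reactants: 20 (3S)-5,7-dihydroxy-3-[(10R)-10-hydroxytetradec-13-enyl]isobenzofuran-1(3H)-one
Product: 21 (3S)-3-[(10R)-10-hydroxytetradec-13-enyl]-5,7-dimethoxyisobenzofuran-1(3H)-one
Conditions: MeI, K2CO3, acetone, reflux
Reagents that add atoms: iodomethane, CI
Why: Williamson O-methylation, since K2CO3 ionises only the two phenols and leaves the secondary C10' alcohol unalkylated.

Step 13
Reactants: 21 (3S)-3-[(10R)-10-hydroxytetradec-13-enyl]-5,7-dimethoxyisobenzofuran-1(3H)-one
Product: 22 (3S)-3-[(10R)-10-acetoxytetradec-13-enyl]-5,7-dimethoxyisobenzofuran-1(3H)-one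
Conditions: Ac2O, pyridine, DMAP (cat.), CH2Cl2, rt
Reagents that add atoms: acetic anhydride, CC(=O)OC(C)=O
Why: DMAP-catalysed acylation of the only free hydroxyl, which also removes the alcohol that would otherwise ketalise with the ketone formed next.

Step 14
Reactants: 22 (3S)-3-[(10R)-10-acetoxytetradec-13-enyl]-5,7-dimethoxyisobenzofuran-1(3H)-one
Product: 23 (3S)-3-[(10R)-10-acetoxy-13-oxotetradecyl]-5,7-dimethoxyisobenzofuran-1(3H)-one
Conditions: PdCl2 (10 mol%), CuCl, O2 (1 atm), DMF/H2O, rt
Reagents that add atoms: water, O (source of the ketone oxygen; O2 is the terminal oxidant)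
Why: Tsuji–Wacker oxidation, in which Markovnikov hydroxypalladation of the terminal alkene by divalent palladium gives the methyl ketone, the acetoxy group two carbons away being too remote to divert the regiochemistry.

**Compound list**

1 | 10-bromodec-1-ene | C=CCCCCCCCCBr | starting material
2 | rac-2-(8-bromooctyl)oxirane | BrCCCCCCCCC1CO1 | intermediate
3 | (R)-2-(8-bromooctyl)oxirane | BrCCCCCCCC[C@@H]1CO1 | intermediate
4 | allylmagnesium bromide | C=CC[Mg]Br | starting material
5 | (5R)-13-bromotridec-1-en-5-ol | BrCCCCCCCC[C@H](CCC=C)O | intermediate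
6 | (5R)-13-bromo-5-(TBSO)tridec-1-ene | BrCCCCCCCC[C@H](CCC=C)O[Si](C)(C)C(C)(C)C | intermediate
7 | methyl (S)-glycidate | COC(=O)[C@@H]1CO1 | starting material
8 | [(9R)-9-(TBSO)tridec-12-enyl]magnesium bromide (formed in the flask) | Br[Mg]CCCCCCCC[C@H](CCC=C)O[Si](C)(C)C(C)(C)C | intermediate
9 | methyl (2S,12R)-12-(TBSO)-2-hydroxyhexadec-15-enoate | COC(=O)[C@@H](O)CCCCCCCCC[C@H](CCC=C)O[Si](C)(C)C(C)(C)C | intermediate
10 | methyl (2S,12R)-2,12-bis(TBSO)hexadec-15-enoate | COC(=O)[C@@H](O[Si](C)(C)C(C)(C)C)CCCCCCCCC[C@H](CCC=C)O[Si](C)(C)C(C)(C)C | intermediate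
11 | (2S,12R)-2,12-bis(TBSO)-N-methoxy-N-methylhexadec-15-enamide | CON(C)C(=O)[C@@H](O[Si](C)(C)C(C)(C)C)CCCCCCCCC[C@H](CCC=C)O[Si](C)(C)C(C)(C)C | intermediate
12 | 2,2,6-trimethyl-4H-1,3-dioxin-4-one | CC1=CC(=O)OC(C)(C)O1 | starting material
13 | lithium 2,2-dimethyl-6-methylidene-6H-1,3-dioxin-4-olate (dienolate of 12, formed in the flask) | [Li+].C=C1C=C([O-])OC(C)(C)O1 | intermediate
14 | 2,2-dimethyl-6-(2-oxopropyl)-4H-1,3-dioxin-4-one | CC(=O)CC1=CC(=O)OC(C)(C)O1 | intermediate
15 | dilithium 2,2-dimethyl-6-(2-oxidoprop-2-enylidene)-6H-1,3-dioxin-4-olate (dianion of 14, formed in the flask) | [Li+].[Li+].C=C([O-])C=C1C=C([O-])OC(C)(C)O1 | intermediate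
16 | 6-[(5S,15R)-5,15-bis(TBSO)-2,4-dioxononadec-18-enyl]-2,2-dimethyl-4H-1,3-dioxin-4-one | CC1(C)OC(=CC(=O)O1)CC(=O)CC(=O)[C@@H](O[Si](C)(C)C(C)(C)C)CCCCCCCCC[C@H](CCC=C)O[Si](C)(C)C(C)(C)C | intermediate
17 | 5-[(1S,11R)-1,11-bis(TBSO)pentadec-14-enyl]-5-hydroxy-2,2-dimethyl-5,6-dihydro-4H-1,3-benzodioxine-4,7(4aH)-dione (aldol adduct, ring carbons C4a and C5 unassigned, formed in the flask) | CC1(C)OC2=CC(=O)CC(O)([C@@H](O[Si](C)(C)C(C)(C)C)CCCCCCCCC[C@H](CCC=C)O[Si](C)(C)C(C)(C)C)C2C(=O)O1 | intermediate
18 | 5-[(1S,11R)-1,11-bis(TBSO)pentadec-14-enyl]-7-hydroxy-2,2-dimethyl-4H-1,3-benzodioxin-4-one | CC1(C)Oc2cc(O)cc(c2C(=O)O1)[C@@H](O[Si](C)(C)C(C)(C)C)CCCCCCCCC[C@H](CCC=C)O[Si](C)(C)C(C)(C)C | intermediate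
19 | 5-[(1S,11R)-1,11-dihydroxypentadec-14-enyl]-7-hydroxy-2,2-dimethyl-4H-1,3-benzodioxin-4-one (formed in the flask) | CC1(C)Oc2cc(O)cc(c2C(=O)O1)[C@@H](O)CCCCCCCCC[C@H](CCC=C)O | intermediate
20 | (3S)-5,7-dihydroxy-3-[(10R)-10-hydroxytetradec-13-enyl]isobenzofuran-1(3H)-one | Oc1cc(O)c2c(c1)[C@H](CCCCCCCCC[C@H](CCC=C)O)OC2=O | intermediate
21 | (3S)-3-[(10R)-10-hydroxytetradec-13-enyl]-5,7-dimethoxyisobenzofuran-1(3H)-one | COc1cc(OC)c2c(c1)[C@H](CCCCCCCCC[C@H](CCC=C)O)OC2=O | intermediate
22 | (3S)-3-[(10R)-10-acetoxytetradec-13-enyl]-5,7-dimethoxyisobenzofuran-1(3H)-one | COc1cc(OC)c2c(c1)[C@H](CCCCCCCCC[C@H](CCC=C)OC(C)=O)OC2=O | intermediate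
23 | (3S)-3-[(10R)-10-acetoxy-13-oxotetradecyl]-5,7-dimethoxyisobenzofuran-1(3H)-one | COc1cc(OC)c2c(c1)[C@H](CCCCCCCCC[C@H](CCC(C)=O)OC(C)=O)OC2=O | target

**Step count and risks**

Total steps: 14. Longest linear sequence: 13 (steps 1–7 and 9–14); step 8 is a one-step side branch.

Steps most likely to fail, riskiest first:

1. Step 10. The aldol closure onto a ketone that sits beside the bulky C3 silyl ether may be slow. O-cyclisation of the enolised diketone or gradual loss of C3 configuration could then compete. The fallback sets out from 16 and returns at 20, opening the dioxinone before the ring is folded. Heating 16 in toluene at 110 °C with methanol should expel acetone by retro-hetero-Diels–Alder reaction to give the acylketene (8S,18R)-8,18-bis(TBSO)docosa-1,21-diene-1,3,5,7-tetrone F1. Methanol should trap it as the open-chain methyl (8S,18R)-8,18-bis(TBSO)-3,5,7-trioxodocos-21-enoate F2. Cs2CO3 in MeOH followed by AcOH should then effect the aldol condensation and aromatisation of this freer chain to methyl 2-[(1S,11R)-1,11-bis(TBSO)pentadec-14-enyl]-4,6-dihydroxybenzoate F3. Bu4NF in THF should strip both silyl groups to methyl 2-[(1S,11R)-1,11-dihydroxypentadec-14-enyl]-4,6-dihydroxybenzoate F4, whose C3 hydroxyl should lactonise onto the methyl ester in the same flask to give 20.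

2. Step 9. The dianion may act as a base toward the hindered α-silyloxy amide, or acylate incompletely, and prolonged exposure to excess base could erode the C3 configuration. The fallback sets out from 10 (with 14) and returns at 16, replacing the acylation by an aldol addition and oxidation. iBu2AlH in CH2Cl2 at –78 °C should reduce 10 to (2S,12R)-2,12-bis(TBSO)hexadec-15-enal F5. Dianion 15, made as in step 9, should add to this aldehyde at –78 °C through its terminal carbon to give 6-[(5S,15R)-5,15-bis(TBSO)-4-hydroxy-2-oxononadec-18-enyl]-2,2-dimethyl-4H-1,3-dioxin-4-one F6 as a mixture at the new carbinol, which does not matter. Dess–Martin periodinane in CH2Cl2 should oxidise the β-hydroxy ketone to the 1,3-diketone 16.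

3. Step 5. The Grignard reagent may add to the ester carbonyl of the glycidate instead of opening the epoxide, and Wurtz homocoupling may erode it while it forms. The fallback sets out from 6 (through 8) and returns at 11, using an epoxide without an ester. Reagent 8 with CuI (10 mol%) should open (S)-4-methoxybenzyl glycidyl ether (COc1ccc(COC[C@@H]2CO2)cc1) at its CH2 to give (2S,12R)-12-(TBSO)-1-(4-methoxybenzyloxy)hexadec-15-en-2-ol F7. TBSOTf and 2,6-lutidine should give 1-{[(2S,12R)-2,12-bis(TBSO)hexadec-15-enyl]oxymethyl}-4-methoxybenzene F8. DDQ in wet buffered CH2Cl2 should cleave the benzyl ether to (2S,12R)-2,12-bis(TBSO)hexadec-15-en-1-ol F9. PhI(OAc)2 with catalytic TEMPO in aqueous MeCN should oxidise the primary alcohol to (2S,12R)-2,12-bis(TBSO)hexadec-15-enoic acid F10. Coupling with MeNHOMe·HCl, EDC·HCl and iPr2NEt should give 11.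

Further compounds
F1 | step 10 | (8S,18R)-8,18-bis(TBSO)docosa-1,21-diene-1,3,5,7-tetrone (acylketene, transient) | O=C=CC(=O)CC(=O)CC(=O)[C@@H](O[Si](C)(C)C(C)(C)C)CCCCCCCCC[C@H](CCC=C)O[Si](C)(C)C(C)(C)C
F2 | step 10 | methyl (8S,18R)-8,18-bis(TBSO)-3,5,7-trioxodocos-21-enoate | COC(=O)CC(=O)CC(=O)CC(=O)[C@@H](O[Si](C)(C)C(C)(C)C)CCCCCCCCC[C@H](CCC=C)O[Si](C)(C)C(C)(C)C
F3 | step 10 | methyl 2-[(1S,11R)-1,11-bis(TBSO)pentadec-14-enyl]-4,6-dihydroxybenzoate | COC(=O)c1c(O)cc(O)cc1[C@@H](O[Si](C)(C)C(C)(C)C)CCCCCCCCC[C@H](CCC=C)O[Si](C)(C)C(C)(C)C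
F4 | step 10 | methyl 2-[(1S,11R)-1,11-dihydroxypentadec-14-enyl]-4,6-dihydroxybenzoate (transient) | COC(=O)c1c(O)cc(O)cc1[C@@H](O)CCCCCCCCC[C@H](CCC=C)O
F5 | step 9 | (2S,12R)-2,12-bis(TBSO)hexadec-15-enal | O=C[C@@H](O[Si](C)(C)C(C)(C)C)CCCCCCCCC[C@H](CCC=C)O[Si](C)(C)C(C)(C)C
F6 | step 9 | 6-[(5S,15R)-5,15-bis(TBSO)-4-hydroxy-2-oxononadec-18-enyl]-2,2-dimethyl-4H-1,3-dioxin-4-one | CC1(C)OC(=CC(=O)O1)CC(=O)CC(O)[C@@H](O[Si](C)(C)C(C)(C)C)CCCCCCCCC[C@H](CCC=C)O[Si](C)(C)C(C)(C)C
F7 | step 5 | (2S,12R)-12-(TBSO)-1-(4-methoxybenzyloxy)hexadec-15-en-2-ol | COc1ccc(COC[C@@H](O)CCCCCCCCC[C@H](CCC=C)O[Si](C)(C)C(C)(C)C)cc1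
F8 | step 5 | 1-{[(2S,12R)-2,12-bis(TBSO)hexadec-15-enyl]oxymethyl}-4-methoxybenzene | COc1ccc(COC[C@@H](O[Si](C)(C)C(C)(C)C)CCCCCCCCC[C@H](CCC=C)O[Si](C)(C)C(C)(C)C)cc1
F9 | step 5 | (2S,12R)-2,12-bis(TBSO)hexadec-15-en-1-ol | OC[C@@H](O[Si](C)(C)C(C)(C)C)CCCCCCCCC[C@H](CCC=C)O[Si](C)(C)C(C)(C)C
F10 | step 5 | (2S,12R)-2,12-bis(TBSO)hexadec-15-enoic acid | OC(=O)[C@@H](O[Si](C)(C)C(C)(C)C)CCCCCCCCC[C@H](CCC=C)O[Si](C)(C)C(C)(C)C
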